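**Retrosynthetic overview**
1. Target ⇐ final double epoxidation of the (1(10)E,4E)-diene butenolide, both oxiranes from the exposed outer faces of the crown conformer.
2. Butenolide ⇐ oxidative chlorocyclocarbonylation of a macrocyclic α-allenol through O6 (C12 from CO; 13-Cl, then 13-OAc).
3. Ten-membered carbocycle ⇐ C6–C7 closure (the bond germacrene synthases make) by intramolecular chromium-mediated SE2′ allenylation of an enal by a propargylic chloride.
4. Seco precursor ⇐ geranyl acetate (C1–C6, C9, C10, C14, C15) + CO (C8) + propargyl chloride (C7, C11, C13); C8 set by asymmetric transfer hydrogenation of an ynone; ester side chain from ethyl 2-(hydroxymethyl)acrylate.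
5. Order of ring formation: carbocycle, then lactone, then the two oxiranes.

Assumption: locants C1–C15 are germacrane locants of the target (O-bearing ring carbons C6 and C8, lactone carbonyl C12, acetoxymethyl carbon C13, methyls C14 on C10 and C15 on C4).

**Route**

Step 1
Reactants: 1 geranyl acetate
Product: 2 (2E,6E)-8-hydroxy-3,7-dimethylocta-2,6-dien-1-yl acetate
Conditions: SeO2 (0.3 equiv), t-BuOOH (70% aq., 3 equiv), salicylic acid (0.1 equiv), CH2Cl2, 0 °C to rt
Reagents that add atoms: selenium dioxide (O=[Se]=O, catalytic oxygen carrier); tert-butyl hydroperoxide (CC(C)(C)OO)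
Why: Catalytic SeO2/t-BuOOH allylic oxidation (ene reaction, then [2,3]-sigmatropic shift) attacks only the (E)-methyl of the electron-rich distal olefin, because the 2,3-olefin is deactivated by the allylic acetate, so the new allylic alcohol is formed with E geometry.

Step 2
Reactants: 2 (2E,6E)-8-hydroxy-3,7-dimethylocta-2,6-dien-1-yl acetate
Product: 3 (2E,6E)-8-[(methoxycarbonyl)oxy]-3,7-dimethylocta-2,6-dien-1-yl acetate
Conditions: ClCO2Me (1.5 equiv), pyridine (2 equiv), CH2Cl2, 0 °C
Reagents that add atoms: methyl chloroformate (COC(=O)Cl)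
Why: Routine O-acylation gives the allylic methyl carbonate, which ionises on zerovalent palladium far faster than the allylic acetate at the other terminus.

Step 3
Reactants: 3 (2E,6E)-8-[(methoxycarbonyl)oxy]-3,7-dimethylocta-2,6-dien-1-yl acetate
Product: 4 methyl (3E,7E)-9-acetoxy-3,7-dimethylnona-3,7-dienoate
Conditions: Pd(OAc)2 (2 mol %), PPh3 (8 mol %), CO (20 atm), toluene, 50 °C
Reagents that add atoms: carbon monoxide ([C-]#[O+])
Why: Tsuji decarboxylative carbonylation: zerovalent palladium formed in situ ionises the carbonate with loss of CO2, CO inserts at the unsubstituted allyl terminus and the liberated methoxide captures the acyl–palladium, giving the β,γ-unsaturated ester with the E olefin retained under neutral conditions that leave the acetate untouched.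

Step 4
Reactants: 4 methyl (3E,7E)-9-acetoxy-3,7-dimethylnona-3,7-dienoate; 5 propargyl chloride
Product: 7 (6E,10E)-1-chloro-12-hydroxy-6,10-dimethyldodeca-6,10-dien-2-yn-4-one, via 3-chloro-1-lithiopropyne 6 (not isolated)
Conditions: 5 (3.3 equiv), n-BuLi (3.2 equiv), THF, −78 °C; BF3·OEt2 (3.3 equiv), −78 °C; then 4, −78 °C, 1 h; sat. aq. NH4Cl, −78 °C to rt
Reagents that add atoms: none
Why: Yamaguchi-type ynone synthesis in which the alkynyllithium–BF3 reagent adds once to each ester carbonyl at −78 °C and the tetrahedral adducts survive until the quench, so the methyl ester becomes the ynone without over-addition or enolisation of the doubly activated C9 methylene while the acetate is cleaved in the same operation to free the C6 hydroxyl.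

Step 5
Reactants: 7 (6E,10E)-1-chloro-12-hydroxy-6,10-dimethyldodeca-6,10-dien-2-yn-4-one
Product: 8 (2E,6E,9S)-12-chloro-3,7-dimethyldodeca-2,6-dien-10-yne-1,9-diol
Conditions: Ru[(S,S)-TsNCH(Ph)CH(Ph)NH](p-cymene) (2 mol %), i-PrOH, rt
Reagents that add atoms: none
Why: Base-free Noyori asymmetric transfer hydrogenation of an ynone, in which the (S,S)-ruthenium amido complex delivers hydride to the carbonyl face that puts the alkynyl group where an aryl group normally sits, setting C8 as S (expected ≥95% ee) without isomerising the skipped olefin or touching the chloride.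

Step 6
Reactants: 8 (2E,6E,9S)-12-chloro-3,7-dimethyldodeca-2,6-dien-10-yne-1,9-diol
Product: 9 (2E,6E,9S)-12-chloro-9-hydroxy-3,7-dimethyldodeca-2,6-dien-10-ynal
Conditions: TEMPO (0.1 equiv), PhI(OAc)2 (1.1 equiv), CH2Cl2, 0 °C to rt
Reagents that add atoms: none
Why: Oxoammonium (TEMPO/PhI(OAc)2) oxidation converts the primary allylic alcohol into the (E)-enal much faster than it touches the secondary propargylic alcohol and does not isomerise the olefin.

Step 7
Reactants: 10 ethyl 2-(hydroxymethyl)acrylate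
Product: 11 ethyl 2-{[(tert-butyldimethylsilyl)oxy]methyl}acrylate
Conditions: TBSCl (1.2 equiv), imidazole (2 equiv), CH2Cl2, 0 °C to rt
Reagents that add atoms: tert-butyldimethylsilyl chloride (CC(C)(C)[Si](C)(C)Cl)
Why: Routine silylation masks the primary hydroxyl that would otherwise self-esterify in the coupling of step 9.

Step 8
Reactants: 11 ethyl 2-{[(tert-butyldimethylsilyl)oxy]methyl}acrylate
Product: 12 2-{[(tert-butyldimethylsilyl)oxy]methyl}acrylic acid
Conditions: LiOH·H2O (2 equiv), THF–H2O (3:1), 0 °C to rt; then 1 M HCl to pH 4 at 0 °C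
Reagents that add atoms: lithium hydroxide ([Li+].[OH-])
Why: Mild saponification of the ethyl ester leaves the silyl ether intact and delivers the acid needed for the Steglich coupling.

Step 9
Reactants: 9 (2E,6E,9S)-12-chloro-9-hydroxy-3,7-dimethyldodeca-2,6-dien-10-ynal; 12 2-{[(tert-butyldimethylsilyl)oxy]methyl}acrylic acid
Product: 13 (2E,6E,9S)-12-chloro-3,7-dimethyl-1-oxododeca-2,6-dien-10-yn-9-yl 2-{[(tert-butyldimethylsilyl)oxy]methyl}acrylate
Conditions: DCC (1.3 equiv), DMAP (0.1 equiv), CH2Cl2, 0 °C to rt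
Reagents that add atoms: none
Why: Steglich esterification acylates the only hydroxyl (C8–OH) with retention of configuration, and the ester also blocks O8 so that only O6 can close the lactone later.

Step 10
Reactants: 13 (2E,6E,9S)-12-chloro-3,7-dimethyl-1-oxododeca-2,6-dien-10-yn-9-yl 2-{[(tert-butyldimethylsilyl)oxy]methyl}acrylate
Product: 15 macrocyclic allenol (6R,8S)-6-hydroxy-12-norgermacra-1(10)E,4E,7(11),11(13)-tetraen-8-yl 2-{[(tert-butyldimethylsilyl)oxy]methyl}acrylate, via propargylchromium dichloride 14 (not isolated)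
Conditions: CrCl2 (8 equiv), DMF–THF (1:3), syringe-pump addition of 13 over 12 h (final 2 mM), rt; aqueous work-up
Reagents that add atoms: none
Why: Proposed new method: two equivalents of divalent chromium reduce the primary propargylic chloride to a propargylchromium species (metal on C13, the unhindered terminus) that adds to the tethered enal through a six-membered SE2′ transition state, forming the C6–C7 bond, the ten-membered ring and an exocyclic allene in one event, with C6 set by 1,3-induction from C8 in a crown-like transition state that keeps the chromium alkoxide and the C8 acyloxy group pseudo-equatorial (6,8-cis, 6R in this intermediate; minor epimer removed by chromatography); the closest known reactions are the intermolecular chromium-mediated (Nozaki–Hiyama type) allenylation of aldehydes by γ-substituted propargyl halides and the Nozaki–Hiyama macrocyclisation of 2-(bromomethyl)acrylates onto enals that builds germacranolide rings.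

Step 11
Reactants: 15 macrocyclic allenol (6R,8S)-6-hydroxy-12-norgermacra-1(10)E,4E,7(11),11(13)-tetraen-8-yl 2-{[(tert-butyldimethylsilyl)oxy]methyl}acrylate
Product: 16 (6R,8S)-13-chloro-8-[(2-{[(tert-butyldimethylsilyl)oxy]methyl}acryloyl)oxy]germacra-1(10)E,4E,7(11)-trien-6,12-olide
Conditions: PdCl2 (5 mol %), CuCl2 (3 equiv), CO (1 atm), propylene oxide (5 equiv), THF, rt
Reagents that add atoms: carbon monoxide ([C-]#[O+]); copper dichloride (Cl[Cu]Cl, chlorine source)
Why: Divalent-palladium chlorocyclocarbonylation of a 2-substituted 2,3-allenol, in which the O6 alkoxycarbonyl–palladium species inserts the proximal allene bond to close the five-membered lactone and the resulting allyl–palladium is cleaved by chloride at the exocyclic terminus C13, giving the 7(11)-unsaturated butenolide directly without touching C6 while propylene oxide traps the HCl that would harm the germacradiene.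

Step 12
Reactants: 16 (6R,8S)-13-chloro-8-[(2-{[(tert-butyldimethylsilyl)oxy]methyl}acryloyl)oxy]germacra-1(10)E,4E,7(11)-trien-6,12-olide
Product: 17 (6R,8S)-13-acetoxy-8-[(2-{[(tert-butyldimethylsilyl)oxy]methyl}acryloyl)oxy]germacra-1(10)E,4E,7(11)-trien-6,12-olide
Conditions: KOAc (3 equiv), DMF, rt
Reagents that add atoms: potassium acetate (CC(=O)[O-].[K+])
Why: SN2 displacement of the primary allylic chloride by acetate installs the 13-acetoxy group under nearly neutral conditions that do not deprotonate C6.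

Step 13
Reactants: 17 (6R,8S)-13-acetoxy-8-[(2-{[(tert-butyldimethylsilyl)oxy]methyl}acryloyl)oxy]germacra-1(10)E,4E,7(11)-trien-6,12-olide
Product: 18 (6R,8S)-13-acetoxy-8-{[2-(hydroxymethyl)acryloyl]oxy}germacra-1(10)E,4E,7(11)-trien-6,12-olide
Conditions: HF·pyridine, pyridine, THF, 0 °C to rt
Reagents that add atoms: none
Why: Buffered HF·pyridine cleaves the primary silyl ether without acyl migration, and it is used before any oxirane is present so that no fluorohydrin or transannular opening can occur.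

Step 14
Reactants: 18 (6R,8S)-13-acetoxy-8-{[2-(hydroxymethyl)acryloyl]oxy}germacra-1(10)E,4E,7(11)-trien-6,12-olide
Product: 19 (1R,4R,5R,6S,8S,10R)-13-acetoxy-1,10:4,5-diepoxy-8-{[2-(hydroxymethyl)acryloyl]oxy}germacr-7(11)-en-6,12-olide (CNP0282791.1)
Conditions: dimethyldioxirane (2.5 equiv, ca. 0.07 M in acetone), CH2Cl2, −20 °C to 0 °C; evaporation, chromatography on deactivated silica
Reagents that add atoms: dimethyldioxirane (CC1(C)OO1)
Why: Dioxirane epoxidation under macrocyclic substrate control, in which the two electron-rich trisubstituted (E)-olefins stand perpendicular to the ring in the crown conformer with C14 and C15 syn, so attack on the exposed outer faces gives the 1β,10α- and 4α,5β-oxiranes (1R,10R and 4R,5R) while the conjugated butenolide and acrylate olefins are too electron-poor to react.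

**Compound list**
1 | geranyl acetate, (2E)-3,7-dimethylocta-2,6-dien-1-yl acetate | CC(=O)OC/C=C(\C)CCC=C(C)C | starting material
2 | (2E,6E)-8-hydroxy-3,7-dimethylocta-2,6-dien-1-yl acetate | CC(=O)OC/C=C(\C)CC/C=C(\C)CO | intermediate
3 | (2E,6E)-8-[(methoxycarbonyl)oxy]-3,7-dimethylocta-2,6-dien-1-yl acetate | CC(=O)OC/C=C(\C)CC/C=C(\C)COC(=O)OC | intermediate
4 | methyl (3E,7E)-9-acetoxy-3,7-dimethylnona-3,7-dienoate | CC(=O)OC/C=C(\C)CC/C=C(\C)CC(=O)OC | intermediate
5 | propargyl chloride (3-chloroprop-1-yne) | ClCC#C | starting material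
6 | 3-chloro-1-lithiopropyne | [Li]C#CCCl | intermediate (not isolated)
7 | (6E,10E)-1-chloro-12-hydroxy-6,10-dimethyldodeca-6,10-dien-2-yn-4-one | OC/C=C(\C)CC/C=C(\C)CC(=O)C#CCCl | intermediate
8 | (2E,6E,9S)-12-chloro-3,7-dimethyldodeca-2,6-dien-10-yne-1,9-diol | OC/C=C(\C)CC/C=C(\C)C[C@H](O)C#CCCl | intermediate
9 | (2E,6E,9S)-12-chloro-9-hydroxy-3,7-dimethyldodeca-2,6-dien-10-ynal | O=C/C=C(\C)CC/C=C(\C)C[C@H](O)C#CCCl | intermediate
10 | ethyl 2-(hydroxymethyl)acrylate | C=C(CO)C(=O)OCC | starting material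
11 | ethyl 2-{[(tert-butyldimethylsilyl)oxy]methyl}acrylate | C=C(CO[Si](C)(C)C(C)(C)C)C(=O)OCC | intermediate
12 | 2-{[(tert-butyldimethylsilyl)oxy]methyl}acrylic acid | C=C(CO[Si](C)(C)C(C)(C)C)C(=O)O | intermediate
13 | (2E,6E,9S)-12-chloro-3,7-dimethyl-1-oxododeca-2,6-dien-10-yn-9-yl 2-{[(tert-butyldimethylsilyl)oxy]methyl}acrylate | O=C/C=C(\C)CC/C=C(\C)C[C@H](OC(=O)C(=C)CO[Si](C)(C)C(C)(C)C)C#CCCl | intermediate
14 | propargylchromium dichloride, {(4S,6E,10E)-4-[(2-{[(tert-butyldimethylsilyl)oxy]methyl}acryloyl)oxy]-6,10-dimethyl-12-oxododeca-6,10-dien-2-yn-1-yl}chromium dichloride | O=C/C=C(\C)CC/C=C(\C)C[C@H](OC(=O)C(=C)CO[Si](C)(C)C(C)(C)C)C#CC[Cr](Cl)Cl | intermediate (not isolated)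
15 | macrocyclic allenol, (6R,8S)-6-hydroxy-12-norgermacra-1(10)E,4E,7(11),11(13)-tetraen-8-yl 2-{[(tert-butyldimethylsilyl)oxy]methyl}acrylate (ten-membered E,E-dienol with exocyclic C7=C11=C13H2) | C=C(CO[Si](C)(C)C(C)(C)C)C(=O)O[C@H]1C/C(C)=C/CC/C(C)=C/[C@@H](O)C1=C=C | intermediate
16 | (6R,8S)-13-chloro-8-[(2-{[(tert-butyldimethylsilyl)oxy]methyl}acryloyl)oxy]germacra-1(10)E,4E,7(11)-trien-6,12-olide | C=C(CO[Si](C)(C)C(C)(C)C)C(=O)O[C@H]1C/C(C)=C/CC/C(C)=C/[C@H]2OC(=O)C(CCl)=C12 | intermediate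
17 | (6R,8S)-13-acetoxy-8-[(2-{[(tert-butyldimethylsilyl)oxy]methyl}acryloyl)oxy]germacra-1(10)E,4E,7(11)-trien-6,12-olide | C=C(CO[Si](C)(C)C(C)(C)C)C(=O)O[C@H]1C/C(C)=C/CC/C(C)=C/[C@H]2OC(=O)C(COC(C)=O)=C12 | intermediate
18 | (6R,8S)-13-acetoxy-8-{[2-(hydroxymethyl)acryloyl]oxy}germacra-1(10)E,4E,7(11)-trien-6,12-olide | C=C(CO)C(=O)O[C@H]1C/C(C)=C/CC/C(C)=C/[C@H]2OC(=O)C(COC(C)=O)=C12 | intermediate
19 | (1R,4R,5R,6S,8S,10R)-13-acetoxy-1,10:4,5-diepoxy-8-{[2-(hydroxymethyl)acryloyl]oxy}germacr-7(11)-en-6,12-olide (CNP0282791.1) | C=C(CO)C(=O)O[C@H]1C[C@@]2(C)O[C@@H]2CC[C@@]2(C)O[C@@H]2[C@H]2OC(=O)C(COC(C)=O)=C12 | target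

**Totals**
Total step count: 14 (steps 7 and 8 are a two-step side branch for the acid 12).
Longest linear sequence: 12 steps (steps 1–6 and 9–14, from geranyl acetate).

**Steps most likely to fail, with fallbacks**

Step 4 (double ester alkynylation). Both ester groups must be consumed cleanly, and the product is a base-sensitive γ-chloro, β,γ-unsaturated ynone. Fallback: the route is left at 4 and passes through a Weinreb amide. MeNHOMe·HCl/AlMe3 (CH2Cl2, 0 °C to rt) converts the methyl ester into the amide and aminolyses the acetate, giving (3E,7E)-9-hydroxy-N-methoxy-N,3,7-trimethylnona-3,7-dienamide F1. Then 2.5 equiv of 6 (THF, −78 to −30 °C) add once through the stable chelate, and the route is rejoined at 7.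

Step 10 (ring closure). Three things can go wrong: 1,4-elimination of the C8 carboxylate from the propargylchromium species to a cumulene, closure through C13 to a twelve-membered cycloalkyne, and a poor ratio at C6. Fallback: the ester is deferred so that the metallated unit carries only a poor leaving group and a bulky C8 substituent. The route is left at 9, which is silylated (TBSOTf, 2,6-lutidine, CH2Cl2, −78 °C) to (2E,6E,9S)-9-[(tert-butyldimethylsilyl)oxy]-12-chloro-3,7-dimethyldodeca-2,6-dien-10-ynal F2. CrCl2 in DMF–THF under high dilution closes it, through its propargylchromium dichloride F3, to the 8-O-silyl macrocyclic allenol F4. PdCl2/CuCl2/CO/propylene oxide then gives the 8-O-silyl 13-chloro butenolide F5, and KOAc in DMF gives the 8-O-silyl 13-acetate F6. HF·pyridine frees the 8-hydroxy 13-acetate F7, and DCC/DMAP coupling with 12 rejoins the route at 17.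

Step 14 (double epoxidation). The facial outcome at both olefins rests on the conformation of the 7(11)-unsaturated lactone, and the product is acid- and silica-sensitive. Fallback: the 4,5-oxirane is set early by reagent control, leaving only one late epoxidation. The route is left at 8. Sharpless epoxidation (Ti(OiPr)4, D-(−)-diethyl tartrate, t-BuOOH, 4 Å sieves, CH2Cl2, −20 °C) gives the (2R,3R)-epoxy diol F8, and TEMPO/PhI(OAc)2 gives the epoxy hydroxy aldehyde F9. DCC/DMAP with 12 gives the epoxy ester F10. CrCl2 closes it, through its propargylchromium dichloride F11, to the 4,5-epoxy macrocyclic allenol F12. PdCl2/CuCl2/CO/propylene oxide gives the 4,5-epoxy 13-chloro butenolide F13, and KOAc gives the 4,5-epoxy 13-acetate F14. Bu4NF buffered with AcOH (HF is avoided because of the oxirane) gives the desilylated 4,5-epoxy 1(10)-ene F15. One equivalent of dimethyldioxirane on the remaining 1(10)-olefin rejoins the route at 19.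

**Further compounds**
F1 | step 4 | (3E,7E)-9-hydroxy-N-methoxy-N,3,7-trimethylnona-3,7-dienamide | OC/C=C(\C)CC/C=C(\C)CC(=O)N(C)OC
F2 | step 10 | (2E,6E,9S)-9-[(tert-butyldimethylsilyl)oxy]-12-chloro-3,7-dimethyldodeca-2,6-dien-10-ynal | O=C/C=C(\C)CC/C=C(\C)C[C@H](O[Si](C)(C)C(C)(C)C)C#CCCl
F3 | step 10 | {(4S,6E,10E)-4-[(tert-butyldimethylsilyl)oxy]-6,10-dimethyl-12-oxododeca-6,10-dien-2-yn-1-yl}chromium dichloride | O=C/C=C(\C)CC/C=C(\C)C[C@H](O[Si](C)(C)C(C)(C)C)C#CC[Cr](Cl)Cl
F4 | step 10 | (6R,8S)-8-[(tert-butyldimethylsilyl)oxy]-12-norgermacra-1(10)E,4E,7(11),11(13)-tetraen-6-ol | CC(C)(C)[Si](C)(C)O[C@H]1C/C(C)=C/CC/C(C)=C/[C@@H](O)C1=C=C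
F5 | step 10 | (6R,8S)-8-[(tert-butyldimethylsilyl)oxy]-13-chlorogermacra-1(10)E,4E,7(11)-trien-6,12-olide | CC(C)(C)[Si](C)(C)O[C@H]1C/C(C)=C/CC/C(C)=C/[C@H]2OC(=O)C(CCl)=C12
F6 | step 10 | (6R,8S)-13-acetoxy-8-[(tert-butyldimethylsilyl)oxy]germacra-1(10)E,4E,7(11)-trien-6,12-olide | CC(C)(C)[Si](C)(C)O[C@H]1C/C(C)=C/CC/C(C)=C/[C@H]2OC(=O)C(COC(C)=O)=C12
F7 | step 10 | (6R,8S)-13-acetoxy-8-hydroxygermacra-1(10)E,4E,7(11)-trien-6,12-olide | O[C@H]1C/C(C)=C/CC/C(C)=C/[C@H]2OC(=O)C(COC(C)=O)=C12
F8 | step 14 | (2R,3R,6E,9S)-12-chloro-2,3-epoxy-3,7-dimethyldodec-6-en-10-yne-1,9-diol | OC[C@H]1O[C@]1(C)CC/C=C(\C)C[C@H](O)C#CCCl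
F9 | step 14 | (2S,3R,6E,9S)-12-chloro-2,3-epoxy-9-hydroxy-3,7-dimethyldodec-6-en-10-ynal | O=C[C@H]1O[C@]1(C)CC/C=C(\C)C[C@H](O)C#CCCl
F10 | step 14 | (2S,3R,6E,9S)-12-chloro-2,3-epoxy-3,7-dimethyl-1-oxododec-6-en-10-yn-9-yl 2-{[(tert-butyldimethylsilyl)oxy]methyl}acrylate | O=C[C@H]1O[C@]1(C)CC/C=C(\C)C[C@H](OC(=O)C(=C)CO[Si](C)(C)C(C)(C)C)C#CCCl
F11 | step 14 | propargylchromium dichloride of F10, {(4S,6E,10R,11S)-4-[(2-{[(tert-butyldimethylsilyl)oxy]methyl}acryloyl)oxy]-10,11-epoxy-6,10-dimethyl-12-oxododec-6-en-2-yn-1-yl}chromium dichloride | O=C[C@H]1O[C@]1(C)CC/C=C(\C)C[C@H](OC(=O)C(=C)CO[Si](C)(C)C(C)(C)C)C#CC[Cr](Cl)Cl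
F12 | step 14 | (4R,5R,6S,8S)-4,5-epoxy-6-hydroxy-12-norgermacra-1(10)E,7(11),11(13)-trien-8-yl 2-{[(tert-butyldimethylsilyl)oxy]methyl}acrylate | C=C(CO[Si](C)(C)C(C)(C)C)C(=O)O[C@H]1C/C(C)=C/CC[C@@]2(C)O[C@@H]2[C@@H](O)C1=C=C
F13 | step 14 | (4R,5R,6S,8S)-13-chloro-4,5-epoxy-8-[(2-{[(tert-butyldimethylsilyl)oxy]methyl}acryloyl)oxy]germacra-1(10)E,7(11)-dien-6,12-olide | C=C(CO[Si](C)(C)C(C)(C)C)C(=O)O[C@H]1C/C(C)=C/CC[C@@]2(C)O[C@@H]2[C@H]2OC(=O)C(CCl)=C12
F14 | step 14 | (4R,5R,6S,8S)-13-acetoxy-4,5-epoxy-8-[(2-{[(tert-butyldimethylsilyl)oxy]methyl}acryloyl)oxy]germacra-1(10)E,7(11)-dien-6,12-olide | C=C(CO[Si](C)(C)C(C)(C)C)C(=O)O[C@H]1C/C(C)=C/CC[C@@]2(C)O[C@@H]2[C@H]2OC(=O)C(COC(C)=O)=C12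
F15 | step 14 | (4R,5R,6S,8S)-13-acetoxy-4,5-epoxy-8-{[2-(hydroxymethyl)acryloyl]oxy}germacra-1(10)E,7(11)-dien-6,12-olide | C=C(CO)C(=O)O[C@H]1C/C(C)=C/CC[C@@]2(C)O[C@@H]2[C@H]2OC(=O)C(COC(C)=O)=C12
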